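**Retrosynthetic overview**

1. The α-methylene group comes last, by Horner–Wadsworth–Emmons reaction of a C15 phosphonate with formaldehyde; the C5 and C13 acetates come from a diol, and the C13 alcohol from a C13 ketone.
2. The bicyclic core comes from a linear enol ester–dienone by one radical–polar (4+3) annulation: a C4 radical (from the enol ester C4=C18) adds to C3, the δ-carbon of the C13 dienone, closing the 14-membered ring; the phosphonoacetate carbon C15 then adds to C1, the β-carbon, closing the seven-membered lactone.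
3. Enabling feature: in the ε-lactone ring (C15, C16, O, C4, C3, C2, C1) the ester oxygen sits on C4 and C15 is the α-carbon of that same ester, while C3 and C1 lie δ and β to the oxygenated C13. The ring is therefore the sum of a C15–C16–O–C4 unit and a C3–C2–C1 unit, and closing it also closes the macrocycle.
4. The linear precursor comes from an aldehyde–alkyne by Ru-catalysed addition of phosphonoacetic acid to the alkyne and Nozaki–Hiyama–Kishi dienylation/oxidation at C13.
5. The aldehyde–alkyne comes from (R)-linalool (its carbinol carbon becomes C12): SeO2 oxidation, Sharpless epoxidation with 5-exo opening (oxolane ring, C9 and C8), two-carbon homologation, alkynylation and Noyori reduction (C5). Ring order: oxolane first, then carbocycle and lactone together.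

Key step: step 14

Numbering used below (cembrane type): ring carbons C1–C14; C1 carries C15(=C17H2)–C16(=O)–O, whose oxygen is bound to C4; C18, C19, C20 are the methyls on C4, C8, C12; the oxolane oxygen bridges C9 and C12; the target is 1R,4R,5R,8R,9S,12R,13S.

**Step 1**
Reactants: 1 (R)-(−)-linalool
Product: 2 (2E,6R)-2,6-dimethylocta-2,7-diene-1,6-diol
Conditions: SeO2 (0.1 equiv), t-BuOOH (3 equiv), salicylic acid (cat.), CH2Cl2, 23 °C
Reagents that add atoms: tert-butyl hydroperoxide, CC(C)(C)OO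
Why: SeO2-catalysed allylic oxidation (Riley type, ene then [2,3]-shift) is selective for the (E)-methyl of a trisubstituted gem-dimethyl alkene, and the purchased carbinol centre is not touched.

**Step 2**
Reactants: 2 (2E,6R)-2,6-dimethylocta-2,7-diene-1,6-diol
Product: 4 (2R)-2-[(2S,5R)-5-ethenyl-5-methyloxolan-2-yl]propane-1,2-diol, via epoxy diol 3 (not isolated)
Conditions: Ti(Oi-Pr)4 (10 mol%), (−)-diethyl D-tartrate (12 mol%), t-BuOOH, 4 Å MS, CH2Cl2, −20 °C; then camphorsulfonic acid (10 mol%), 0 °C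
Reagents that add atoms: tert-butyl hydroperoxide, CC(C)(C)OO
Why: Sharpless asymmetric epoxidation of the primary allylic alcohol is reagent-controlled (the D-tartrate should give the (2R,3R)-epoxide, the antipode of what the L-tartrate gives with geraniol-type (E)-alcohols), and the tertiary hydroxyl then opens the epoxide 5-exo with inversion at the carbon remote from CH2OH, which sets the cis-2,5-disubstituted oxolane and the C8/C9 relationship.

**Step 3**
Reactants: 4 (2R)-2-[(2S,5R)-5-ethenyl-5-methyloxolan-2-yl]propane-1,2-diol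
Product: 6 (2R)-2-[(2S,5R)-5-ethenyl-5-methyloxolan-2-yl]-2-methyloxirane, via primary tosylate 5 (not isolated)
Conditions: NaH (2.5 equiv), N-tosylimidazole (1.05 equiv), THF, 0 → 23 °C
Reagents that add atoms: none
Why: Selective sulfonylation of the primary alkoxide followed by intramolecular Williamson displacement by the tertiary alkoxide gives the terminal epoxide, and the C–O bond at the quaternary carbon is kept, so no stereocentre changes.

**Step 4**
Reactants: 6 (2R)-2-[(2S,5R)-5-ethenyl-5-methyloxolan-2-yl]-2-methyloxirane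
Product: 7 (4R)-4-hydroxy-4-[(2S,5R)-5-ethenyl-5-methyloxolan-2-yl]-1-(morpholin-4-yl)pentan-1-one
Conditions: 4-acetylmorpholine, LiN(i-Pr)2, THF, −78 °C; add 6, −78 → 23 °C; then H2O
Reagents that add atoms: 4-acetylmorpholine, CC(=O)N1CCOCC1
Why: Lithium amide enolates open terminal epoxides by SN2 attack at the CH2 carbon, so the tertiary carbinol centre is retained and C6–C5 are added as a morpholine amide that serves as acyl donor in the next step.

**Step 5**
Reactants: 7 (4R)-4-hydroxy-4-[(2S,5R)-5-ethenyl-5-methyloxolan-2-yl]-1-(morpholin-4-yl)pentan-1-one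
Product: 8 (6R)-6-hydroxy-6-[(2S,5R)-5-ethenyl-5-methyloxolan-2-yl]-1-(trimethylsilyl)hept-1-yn-3-one
Conditions: ethynyltrimethylsilane (3.5 equiv), n-BuLi (3.3 equiv), THF, −78 → −20 °C; then H2O
Reagents that add atoms: ethynyltrimethylsilane, C#C[Si](C)(C)C
Why: Morpholine amides acylate alkynyllithiums like Weinreb amides (a stable tetrahedral intermediate prevents over-addition), which gives the ynone that holds C4 and C18.

**Step 6**
Reactants: 8 (6R)-6-hydroxy-6-[(2S,5R)-5-ethenyl-5-methyloxolan-2-yl]-1-(trimethylsilyl)hept-1-yn-3-one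
Product: 9 (3R,6R)-6-[(2S,5R)-5-ethenyl-5-methyloxolan-2-yl]-1-(trimethylsilyl)hept-1-yne-3,6-diol
Conditions: Ru[(R,R)-TsDPEN](p-cymene) (2 mol%), i-PrOH, 23 °C
Reagents that add atoms: none
Why: Noyori asymmetric transfer hydrogenation of alkynyl ketones is chemoselective for C=O and reagent-controlled, and the (R,R)-catalyst should give the (R)-propargylic alcohol (C5), the alkynyl group taking the role of the aryl group of aryl ketones.

**Step 7**
Reactants: 9 (3R,6R)-6-[(2S,5R)-5-ethenyl-5-methyloxolan-2-yl]-1-(trimethylsilyl)hept-1-yne-3,6-diol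
Product: 10 (3R,6R)-6-[(2S,5R)-5-ethenyl-5-methyloxolan-2-yl]hept-1-yne-3,6-diol
Conditions: K2CO3 (0.2 equiv), MeOH, 23 °C
Reagents that add atoms: none
Why: Carbonate-catalysed methanolysis of the C(sp)–Si bond is a standard protodesilylation that leaves the alcohols and the alkene untouched.

**Step 8**
Reactants: 10 (3R,6R)-6-[(2S,5R)-5-ethenyl-5-methyloxolan-2-yl]hept-1-yne-3,6-diol
Product: 11 (2S,5R)-2-[(2R,5R)-2,5-bis(triethylsilyloxy)hept-6-yn-2-yl]-5-ethenyl-5-methyloxolane
Conditions: Et3SiOTf (3 equiv), 2,6-lutidine (5 equiv), CH2Cl2, −78 → 0 °C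
Reagents that add atoms: triethylsilyl trifluoromethanesulfonate, CC[Si](CC)(CC)OS(=O)(=O)C(F)(F)F
Why: Silyl triflate silylation covers both the secondary propargylic and the hindered tertiary hydroxyl, which prevents lactol formation between the C8 hydroxyl and the C13 carbonyl made next and removes acidic O–H groups from the metal-mediated steps.

**Step 9**
Reactants: 11 (2S,5R)-2-[(2R,5R)-2,5-bis(triethylsilyloxy)hept-6-yn-2-yl]-5-ethenyl-5-methyloxolane
Product: 12 (2R,5S)-5-[(2R,5R)-2,5-bis(triethylsilyloxy)hept-6-yn-2-yl]-2-methyloxolane-2-carbaldehyde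
Conditions: OsO4 (2 mol%), NaIO4 (4 equiv), 2,6-lutidine, dioxane/H2O 3:1, 23 °C
Reagents that add atoms: sodium periodate (terminal oxidant, oxygen delivered through OsO4), [Na+].[O-]I(=O)(=O)=O
Why: Lemieux–Johnson cleavage (dihydroxylation, then glycol cleavage) is selective for the alkene over the terminal alkyne and gives a non-enolisable α-alkoxy aldehyde, so C12 cannot epimerise.

**Step 10**
Reactants: 12 (2R,5S)-5-[(2R,5R)-2,5-bis(triethylsilyloxy)hept-6-yn-2-yl]-2-methyloxolane-2-carbaldehyde; 13 2-(diethoxyphosphoryl)acetic acid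
Product: 14 (3R,6R)-6-[(2S,5R)-5-formyl-5-methyloxolan-2-yl]-3,6-bis(triethylsilyloxy)hept-1-en-2-yl 2-(diethoxyphosphoryl)acetate
Conditions: [RuCl2(p-cymene)]2 (2 mol%), P(2-furyl)3 (4 mol%), Na2CO3 (4 mol%), toluene, 60 °C
Reagents that add atoms: none
Why: Ruthenium-catalysed Markovnikov addition of a carboxylic acid to a terminal alkyne gives the 1,1-disubstituted enol ester directly under nearly neutral conditions that tolerate the aldehyde, the silyl ethers and the phosphonate.

**Step 11**
Reactants: 15 acrolein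
Product: 16 (1E)-1-iodobuta-1,3-diene
Conditions: CHI3 (2 equiv), CrCl2 (6 equiv), THF, 0 °C; used as a cold solution
Reagents that add atoms: iodoform, IC(I)I
Why: Takai olefination of an aldehyde through a geminal dichromium carbenoid gives the (E)-alkenyl iodide.

**Step 12**
Reactants: 14 (3R,6R)-6-[(2S,5R)-5-formyl-5-methyloxolan-2-yl]-3,6-bis(triethylsilyloxy)hept-1-en-2-yl 2-(diethoxyphosphoryl)acetate; 16 (1E)-1-iodobuta-1,3-diene
Product: 17 (3R,6R)-6-[(2S,5R)-5-[(2E)-1-hydroxypenta-2,4-dien-1-yl]-5-methyloxolan-2-yl]-3,6-bis(triethylsilyloxy)hept-1-en-2-yl 2-(diethoxyphosphoryl)acetate (both carbinol epimers)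
Conditions: CrCl2 (4 equiv), NiCl2 (2 mol%), DMSO/THF, 23 °C
Reagents that add atoms: none
Why: Nozaki–Hiyama–Kishi coupling adds the alkenylchromium species chemoselectively to the hindered aldehyde in the presence of the enol ester and the acidic phosphonoacetate with retention of the (E)-diene, and the new carbinol centre is removed in step 13.

**Step 13**
Reactants: 17 (3R,6R)-6-[(2S,5R)-5-[(2E)-1-hydroxypenta-2,4-dien-1-yl]-5-methyloxolan-2-yl]-3,6-bis(triethylsilyloxy)hept-1-en-2-yl 2-(diethoxyphosphoryl)acetate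
Product: 18 (3R,6R)-6-[(2S,5R)-5-methyl-5-[(2E)-penta-2,4-dienoyl]oxolan-2-yl]-3,6-bis(triethylsilyloxy)hept-1-en-2-yl 2-(diethoxyphosphoryl)acetate
Conditions: MnO2 (20 equiv), CH2Cl2, 23 °C; used at once
Reagents that add atoms: none
Why: MnO2 oxidises only the doubly allylic secondary alcohol, under neutral heterogeneous conditions, to the terminal (E)-dienone.

**Step 14**
Reactants: 18 (3R,6R)-6-[(2S,5R)-5-methyl-5-[(2E)-penta-2,4-dienoyl]oxolan-2-yl]-3,6-bis(triethylsilyloxy)hept-1-en-2-yl 2-(diethoxyphosphoryl)acetate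
Product: 20 (1R,4R,5R,8R,9S,12R)-15-(diethoxyphosphoryl)-13-oxo-5,8-bis(triethylsilyloxy)-9,12-epoxycembran-16,4-olide (C15 epimers), via macrocyclic enone 19 (not isolated)
Conditions: Fe(acac)3 (0.5 equiv), PhSiH2(Oi-Pr) (2.5 equiv), THF/i-PrOH 10:1, 40 °C, syringe-pump addition of 18 to a final 1 mM; then DBU (3 equiv), LiCl (5 equiv), 23 °C
Reagents that add atoms: none
Why: Proposed new method: an iron hydride should transfer a hydrogen atom to C18 of the enol ester (the most electron-rich alkene), the tertiary α-acyloxy C4 radical adds to the unsubstituted δ-carbon C3 of the dienone in a 14-endo-trig macrocyclization, and reduction of the delocalized radical by divalent iron with protonation gives enone 19; DBU/LiCl then ionizes the phosphonoacetate C15–H and the carbanion closes the ε-lactone by 7-exo-trig Michael addition to C1. The closest known reaction types are metal-hydride hydrogen-atom-transfer Giese couplings of heteroatom-substituted olefins with enones, the radical–polar crossover annulations that follow them, radical 14-endo macrocyclizations onto enones used for cembranoids, and 1,6- then 1,4-additions of bis-nucleophiles to dienones; their combination as a macrocyclizing (4+3) annulation is new. C4 is set by 1,2-induction from C5: with the forming C3–C4 bond antiperiplanar to C5–C6 in the ring backbone, the C18 methyl should take the position anti to the bulky OSiEt3 group and the two C–O bonds stay gauche, which gives 4R. C1 is set under thermodynamic control, because Michael addition of the stabilized carbanion is reversible, and the 1R epimer that lets the ten-atom bridge leave the oxepanone pseudo-equatorially at both C4 and C1 is expected to be favoured; C15 forms as a mixture and is erased in step 18. The step needs hydrogen-atom transfer to the enol ester rather than to the dienone (expected from the preference of such hydrides for electron-rich 1,1-disubstituted olefins), 1,6- rather than 1,4-radical addition (C3 is unsubstituted and gives the most delocalized radical), and ring closure rather than oligomerization (high dilution).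

**Step 15**
Reactants: 20 (1R,4R,5R,8R,9S,12R)-15-(diethoxyphosphoryl)-13-oxo-5,8-bis(triethylsilyloxy)-9,12-epoxycembran-16,4-olide
Product: 21 (1R,4R,5R,8R,9S,12R,13S)-15-(diethoxyphosphoryl)-13-hydroxy-5,8-bis(triethylsilyloxy)-9,12-epoxycembran-16,4-olide
Conditions: (R)-2-methyl-CBS-oxazaborolidine (0.3 equiv), BH3·SMe2 (1.5 equiv), THF, −30 °C; then MeOH
Reagents that add atoms: none
Why: Corey–Bakshi–Shibata reduction with the quaternary C12 as large group and C14H2 as small group should give the 13S alcohol with the (R)-catalyst by reagent control, while lactone, phosphonate and silyl ethers are inert to borane at low temperature.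

**Step 16**
Reactants: 21 (1R,4R,5R,8R,9S,12R,13S)-15-(diethoxyphosphoryl)-13-hydroxy-5,8-bis(triethylsilyloxy)-9,12-epoxycembran-16,4-olide
Product: 22 (1R,4R,5R,8R,9S,12R,13S)-15-(diethoxyphosphoryl)-5,8,13-trihydroxy-9,12-epoxycembran-16,4-olide
Conditions: HF·pyridine, pyridine/THF, 0 → 23 °C
Reagents that add atoms: none
Why: Fluoride-driven cleavage of both triethylsilyl ethers under buffered conditions leaves the lactone and the phosphonate untouched and changes no stereocentre.

**Step 17**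
Reactants: 22 (1R,4R,5R,8R,9S,12R,13S)-15-(diethoxyphosphoryl)-5,8,13-trihydroxy-9,12-epoxycembran-16,4-olide
Product: 23 (1R,4R,5R,8R,9S,12R,13S)-5,13-diacetoxy-15-(diethoxyphosphoryl)-8-hydroxy-9,12-epoxycembran-16,4-olide
Conditions: Ac2O (6 equiv), pyridine, DMAP (0.1 equiv), CH2Cl2, 0 → 23 °C
Reagents that add atoms: acetic anhydride, CC(=O)OC(C)=O
Why: DMAP-catalysed acylation esterifies the two secondary hydroxyls, while the tertiary C8 hydroxyl is too hindered to react at ambient temperature.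

**Step 18**
Reactants: 23 (1R,4R,5R,8R,9S,12R,13S)-5,13-diacetoxy-15-(diethoxyphosphoryl)-8-hydroxy-9,12-epoxycembran-16,4-olide
Product: 24 querciformolide C
Conditions: paraformaldehyde (10 equiv), K2CO3 (3 equiv), 18-crown-6 (cat.), THF, 40 °C
Reagents that add atoms: formaldehyde (as paraformaldehyde), C=O
Why: Horner–Wadsworth–Emmons olefination of an α-phosphono lactone with formaldehyde is the standard entry to α-methylene lactones and removes the undefined C15 centre, under conditions that should spare the acetates.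

**Compound list**

1 | (R)-(−)-linalool, (3R)-3,7-dimethylocta-1,6-dien-3-ol | C=C[C@@](O)(C)CCC=C(C)C | starting material
2 | (2E,6R)-2,6-dimethylocta-2,7-diene-1,6-diol | C=C[C@@](O)(C)CC/C=C(\C)CO | intermediate
3 | [(2R,3R)-3-[(3R)-3-hydroxy-3-methylpent-4-en-1-yl]-2-methyloxiran-2-yl]methanol | C=C[C@@](O)(C)CC[C@H]1O[C@]1(C)CO | intermediate (not isolated)
4 | (2R)-2-[(2S,5R)-5-ethenyl-5-methyloxolan-2-yl]propane-1,2-diol | C=C[C@@]1(C)CC[C@H](O1)[C@](C)(O)CO | intermediate
5 | (2R)-2-[(2S,5R)-5-ethenyl-5-methyloxolan-2-yl]-2-hydroxypropyl 4-methylbenzenesulfonate | C=C[C@@]1(C)CC[C@H](O1)[C@](C)(O)COS(=O)(=O)c1ccc(C)cc1 | intermediate (not isolated)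
6 | (2R)-2-[(2S,5R)-5-ethenyl-5-methyloxolan-2-yl]-2-methyloxirane | C=C[C@@]1(C)CC[C@H](O1)[C@@]2(C)CO2 | intermediate
7 | (4R)-4-hydroxy-4-[(2S,5R)-5-ethenyl-5-methyloxolan-2-yl]-1-(morpholin-4-yl)pentan-1-one | C=C[C@@]1(C)CC[C@H](O1)[C@](C)(O)CCC(=O)N1CCOCC1 | intermediate
8 | (6R)-6-hydroxy-6-[(2S,5R)-5-ethenyl-5-methyloxolan-2-yl]-1-(trimethylsilyl)hept-1-yn-3-one | C=C[C@@]1(C)CC[C@H](O1)[C@](C)(O)CCC(=O)C#C[Si](C)(C)C | intermediate
9 | (3R,6R)-6-[(2S,5R)-5-ethenyl-5-methyloxolan-2-yl]-1-(trimethylsilyl)hept-1-yne-3,6-diol | C=C[C@@]1(C)CC[C@H](O1)[C@](C)(O)CC[C@@H](O)C#C[Si](C)(C)C | intermediate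
10 | (3R,6R)-6-[(2S,5R)-5-ethenyl-5-methyloxolan-2-yl]hept-1-yne-3,6-diol | C=C[C@@]1(C)CC[C@H](O1)[C@](C)(O)CC[C@@H](O)C#C | intermediate
11 | (2S,5R)-2-[(2R,5R)-2,5-bis(triethylsilyloxy)hept-6-yn-2-yl]-5-ethenyl-5-methyloxolane | C=C[C@@]1(C)CC[C@H](O1)[C@](C)(O[Si](CC)(CC)CC)CC[C@@H](O[Si](CC)(CC)CC)C#C | intermediate
12 | (2R,5S)-5-[(2R,5R)-2,5-bis(triethylsilyloxy)hept-6-yn-2-yl]-2-methyloxolane-2-carbaldehyde | O=C[C@@]1(C)CC[C@H](O1)[C@](C)(O[Si](CC)(CC)CC)CC[C@@H](O[Si](CC)(CC)CC)C#C | intermediate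
13 | 2-(diethoxyphosphoryl)acetic acid | OC(=O)CP(=O)(OCC)OCC | starting material
14 | (3R,6R)-6-[(2S,5R)-5-formyl-5-methyloxolan-2-yl]-3,6-bis(triethylsilyloxy)hept-1-en-2-yl 2-(diethoxyphosphoryl)acetate | O=C[C@@]1(C)CC[C@H](O1)[C@](C)(O[Si](CC)(CC)CC)CC[C@@H](O[Si](CC)(CC)CC)C(=C)OC(=O)CP(=O)(OCC)OCC | intermediate
15 | acrolein (prop-2-enal) | C=CC=O | starting material
16 | (1E)-1-iodobuta-1,3-diene | I/C=C/C=C | intermediate
17 | (3R,6R)-6-[(2S,5R)-5-[(2E)-1-hydroxypenta-2,4-dien-1-yl]-5-methyloxolan-2-yl]-3,6-bis(triethylsilyloxy)hept-1-en-2-yl 2-(diethoxyphosphoryl)acetate (carbinol epimers) | C=C/C=C/C(O)[C@@]1(C)CC[C@H](O1)[C@](C)(O[Si](CC)(CC)CC)CC[C@@H](O[Si](CC)(CC)CC)C(=C)OC(=O)CP(=O)(OCC)OCC | intermediate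
18 | (3R,6R)-6-[(2S,5R)-5-methyl-5-[(2E)-penta-2,4-dienoyl]oxolan-2-yl]-3,6-bis(triethylsilyloxy)hept-1-en-2-yl 2-(diethoxyphosphoryl)acetate | C=C/C=C/C(=O)[C@@]1(C)CC[C@H](O1)[C@](C)(O[Si](CC)(CC)CC)CC[C@@H](O[Si](CC)(CC)CC)C(=C)OC(=O)CP(=O)(OCC)OCC | intermediate
19 | 14-membered (E)-enone (C14=C1, C13 ketone) with C4 (diethoxyphosphoryl)acetate, 5,8-bis(triethylsilyloxy), 9,12-epoxy; 4R,5R,8R,9S,12R | CCOP(=O)(OCC)CC(=O)O[C@]1(C)CC/C=C/C(=O)[C@@]2(C)CC[C@H](O2)[C@](C)(O[Si](CC)(CC)CC)CC[C@H]1O[Si](CC)(CC)CC | intermediate (not isolated)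
20 | (1R,4R,5R,8R,9S,12R)-15-(diethoxyphosphoryl)-13-oxo-5,8-bis(triethylsilyloxy)-9,12-epoxycembran-16,4-olide (C15 epimers) | CCOP(=O)(OCC)C1C(=O)O[C@]2(C)CC[C@@H]1CC(=O)[C@@]1(C)CC[C@H](O1)[C@](C)(O[Si](CC)(CC)CC)CC[C@H]2O[Si](CC)(CC)CC | intermediate
21 | (1R,4R,5R,8R,9S,12R,13S)-15-(diethoxyphosphoryl)-13-hydroxy-5,8-bis(triethylsilyloxy)-9,12-epoxycembran-16,4-olide | CCOP(=O)(OCC)C1C(=O)O[C@]2(C)CC[C@@H]1C[C@H](O)[C@@]1(C)CC[C@H](O1)[C@](C)(O[Si](CC)(CC)CC)CC[C@H]2O[Si](CC)(CC)CC | intermediate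
22 | (1R,4R,5R,8R,9S,12R,13S)-15-(diethoxyphosphoryl)-5,8,13-trihydroxy-9,12-epoxycembran-16,4-olide | CCOP(=O)(OCC)C1C(=O)O[C@]2(C)CC[C@@H]1C[C@H](O)[C@@]1(C)CC[C@H](O1)[C@](C)(O)CC[C@H]2O | intermediate
23 | (1R,4R,5R,8R,9S,12R,13S)-5,13-diacetoxy-15-(diethoxyphosphoryl)-8-hydroxy-9,12-epoxycembran-16,4-olide | CCOP(=O)(OCC)C1C(=O)O[C@]2(C)CC[C@@H]1C[C@H](OC(C)=O)[C@@]1(C)CC[C@H](O1)[C@](C)(O)CC[C@H]2OC(C)=O | intermediate
24 | querciformolide C | C=C1C(=O)O[C@]2(C)CC[C@@H]1C[C@H](OC(C)=O)[C@@]1(C)CC[C@H](O1)[C@](C)(O)CC[C@H]2OC(C)=O | target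

**Step count and risks**

Total steps: 18. Longest linear sequence: 17 (steps 1–10 and 12–18 from linalool; step 11 is a one-step branch).

Steps most likely to fail:

1. Step 14 (Proposed new method). The C4 radical may be quenched, or the dienone reduced, before the ring closes. The radical addition may show poor facial selectivity at C4, and the Michael closure may stall or give the wrong C1 epimer. The fallback uses known chemistry, sets out from 12 and comes back to the route at 19, which is then closed to 20 with DBU/LiCl as in the second stage of step 14.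
   - Addition of CH2=CHMgBr to the aldehyde should give the allylic alcohol F1.
   - Markovnikov hydration of the terminal alkyne with Ph3PAuNTf2 in wet dioxane should give the methyl ketone F2.
   - Chelation-controlled addition of di(but-3-enyl)zinc, promoted by EtZnCl, to the α-silyloxy ketone sets C4 on the chelate face away from C6 (4R) and should give the diene diol F3. If Felkin control prevailed, the roles of methyl and butenyl would be exchanged.
   - Ring-closing metathesis with the second-generation Grubbs catalyst at high dilution closes the 14-membered ring at C1=C14 to the macrocyclic allylic alcohol F4.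
   - MnO2 should give the macrocyclic enone F5.
   - Acylation of the C4 hydroxyl with bromoacetyl bromide/pyridine gives the bromoacetate F6, and Arbuzov reaction with P(OEt)3 delivers 19.

2. Step 10. Conversion may be low, or Markovnikov regioselectivity may be lost, next to the bulky C5 silyl ether. The fallback sets out from 11 and comes back at 14.
   - Copper-catalysed α-selective protoboration of the alkyne (CuCl, 1,3-dimesitylimidazol-2-ylidene, NaOt-Bu, B2pin2, MeOH) should give the 1,1-disubstituted alkenylboronate F7.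
   - OsO4/NaIO4 should cleave the monosubstituted vinyl group in preference to the electron-poor boryl alkene, giving the boryl aldehyde F8.
   - Cu(OAc)2-promoted oxidative C–O coupling of F8 with acid 13 (Chan–Lam type) forms enol ester 14.

3. Step 15. The conformational bias of the macrocycle may override reagent control and deliver hydride to the wrong face of the C13 ketone. The fallback sets out from 20 and comes back at 21.
   - Reduction with the antipodal catalyst (or NaBH4) is taken to the 13R alcohol F9.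
   - Mitsunobu inversion with 4-nitrobenzoic acid, PPh3 and DIAD should give the 13S 4-nitrobenzoate F10.
   - K2CO3/MeOH cleaves the nitrobenzoate to 21.

**Further compounds**

F1 | step 14 | 1-[(2R,5S)-5-[(2R,5R)-2,5-bis(triethylsilyloxy)hept-6-yn-2-yl]-2-methyloxolan-2-yl]prop-2-en-1-ol (epimers) | C=CC(O)[C@@]1(C)CC[C@H](O1)[C@](C)(O[Si](CC)(CC)CC)CC[C@@H](O[Si](CC)(CC)CC)C#C
F2 | step 14 | (3R,6R)-6-[(2S,5R)-5-(1-hydroxyprop-2-en-1-yl)-5-methyloxolan-2-yl]-3,6-bis(triethylsilyloxy)heptan-2-one | C=CC(O)[C@@]1(C)CC[C@H](O1)[C@](C)(O[Si](CC)(CC)CC)CC[C@@H](O[Si](CC)(CC)CC)C(C)=O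
F3 | step 14 | seco diene diol, 4R tertiary alcohol carrying but-3-enyl at C4 and the C13 vinyl carbinol | C=CC(O)[C@@]1(C)CC[C@H](O1)[C@](C)(O[Si](CC)(CC)CC)CC[C@@H](O[Si](CC)(CC)CC)[C@](C)(O)CCC=C
F4 | step 14 | 14-membered (E)-allylic alcohol (C1=C14, C13–OH, C4–OH) | O[C@]1(C)CC/C=C/C(O)[C@@]2(C)CC[C@H](O2)[C@](C)(O[Si](CC)(CC)CC)CC[C@H]1O[Si](CC)(CC)CC
F5 | step 14 | 14-membered (E)-enone with free C4 hydroxyl | O[C@]1(C)CC/C=C/C(=O)[C@@]2(C)CC[C@H](O2)[C@](C)(O[Si](CC)(CC)CC)CC[C@H]1O[Si](CC)(CC)CC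
F6 | step 14 | C4 bromoacetate of the 14-membered enone | BrCC(=O)O[C@]1(C)CC/C=C/C(=O)[C@@]2(C)CC[C@H](O2)[C@](C)(O[Si](CC)(CC)CC)CC[C@H]1O[Si](CC)(CC)CC
F7 | step 10 | 2-[(3R,6R)-6-[(2S,5R)-5-ethenyl-5-methyloxolan-2-yl]-3,6-bis(triethylsilyloxy)hept-1-en-2-yl]-4,4,5,5-tetramethyl-1,3,2-dioxaborolane | C=C[C@@]1(C)CC[C@H](O1)[C@](C)(O[Si](CC)(CC)CC)CC[C@@H](O[Si](CC)(CC)CC)C(=C)B2OC(C)(C)C(C)(C)O2
F8 | step 10 | (2R,5S)-2-methyl-5-[(2R,5R)-6-(4,4,5,5-tetramethyl-1,3,2-dioxaborolan-2-yl)-2,5-bis(triethylsilyloxy)hept-6-en-2-yl]oxolane-2-carbaldehyde | O=C[C@@]1(C)CC[C@H](O1)[C@](C)(O[Si](CC)(CC)CC)CC[C@@H](O[Si](CC)(CC)CC)C(=C)B2OC(C)(C)C(C)(C)O2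
F9 | step 15 | 13R epimer of 21 | CCOP(=O)(OCC)C1C(=O)O[C@]2(C)CC[C@@H]1C[C@@H](O)[C@@]1(C)CC[C@H](O1)[C@](C)(O[Si](CC)(CC)CC)CC[C@H]2O[Si](CC)(CC)CC
F10 | step 15 | 13S 4-nitrobenzoate of 21 | CCOP(=O)(OCC)C1C(=O)O[C@]2(C)CC[C@@H]1C[C@H](OC(=O)c3ccc(cc3)[N+](=O)[O-])[C@@]1(C)CC[C@H](O1)[C@](C)(O[Si](CC)(CC)CC)CC[C@H]2O[Si](CC)(CC)CC
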